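**Retrosynthetic overview**
1. Target 25 comes from the 6α,8α-diol 21 by angeloylation of its only secondary hydroxyl and desilylation. Diol 21 comes from labda-7,14-dien-6-one 18 by α-face epoxidation, reductive C7–O cleavage and equatorial-selective ketone reduction.
2. The enabling feature lies in ring B. The oxygen-bearing carbons C6 and C8 stand 1,3 across C7 (aldol retron) and 1,5 through C5–C10–C9 (Michael retron), and C5–C10 is also the ring A/ring B fusion bond.
3. Cutting C5–C10 and C7–C8 unfolds both rings into one acyclic chain, C7–C6–C5–C4–C3–C2–C1–C10–C9–C8 (enedione 15). Its C6 methyl ketone is a C5/C7 bis-nucleophile and its C8–C9–C10 enone a C10/C8 bis-electrophile. Ring A forms first, ring B second.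
4. Enedione 15 comes from a Negishi union (C1–C10) of alkylzinc 14 (from mesityl oxide and allylsilane) with enol triflate 9 of the symmetric 3-alkylpentane-2,4-dione 8.
5. Dione 8 comes from acetylacetone and iodide 6, which brings C13 from (R)-linalool after oxidative cleavage and loss of one carbon.

Key step: step 9

Remark: labdane numbering is used (C17 is the methyl on C8, C20 the methyl on C10). (R)-(−)-linalool of high enantiomeric purity and angelic acid are taken as commercial.

**Step 1**
Reactants: 1 (R)-(−)-linalool
Product: 2 (3R)-3,7-dimethyl-3-(triethylsilyloxy)octa-1,6-diene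
Conditions: Et3SiCl, imidazole, DMAP (cat.), DMF, rt to 40 °C
Reagents that add atoms: chlorotriethylsilane CC[Si](Cl)(CC)CC
Why: Silyl ether protection of the tertiary allylic alcohol leaves the chiral-pool C13 stereocentre unchanged and masks the hydroxyl that would later add to the ring B enone in an oxa-Michael reaction.

**Step 2**
Reactants: 2 (3R)-3,7-dimethyl-3-(triethylsilyloxy)octa-1,6-diene
Product: 4 (4R)-4-methyl-4-(triethylsilyloxy)hex-5-enoic acid, via TES-aldehyde 3 (not isolated)
Conditions: O3 (one equivalent), MeCN/H2O 9:1, 0 °C; then NaClO2, NaH2PO4, 0 °C to rt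
Reagents that add atoms: ozone [O-][O+]=O; sodium chlorite [Na+].[O-]Cl=O
Why: Ozonolysis picks the electron-rich trisubstituted alkene over the hindered vinyl group, water turns the carbonyl oxide directly into aldehyde 3 plus hydrogen peroxide, and the following Pinnick oxidation uses that peroxide as its hypochlorite scavenger.

**Step 3**
Reactants: 4 (4R)-4-methyl-4-(triethylsilyloxy)hex-5-enoic acid
Product: 6 (3R)-5-iodo-3-methyl-3-(triethylsilyloxy)pent-1-ene, via thiohydroxamate ester 5 (not isolated)
Conditions: N-hydroxypyridine-2-thione, DCC, DMAP (cat.), CH2Cl2, 0 °C, dark; then CHI3, visible light, rt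
Reagents that add atoms: iodoform IC(I)I
Why: In this Barton decarboxylative iodination the thiohydroxamate ester fragments under light to the primary C11 radical, which abstracts iodine from iodoform in a neutral radical chain that tolerates the vinyl group and silyl ether and removes the one surplus carbon.

**Step 4**
Reactants: 6 (3R)-5-iodo-3-methyl-3-(triethylsilyloxy)pent-1-ene; 7 pentane-2,4-dione
Product: 8 3-[(3R)-3-methyl-3-(triethylsilyloxy)pent-4-en-1-yl]pentane-2,4-dione
Conditions: K2CO3, excess 7, acetone, reflux
Reagents that add atoms: none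
Why: This is an SN2 C-alkylation of the soft acetylacetonate by an unhindered primary iodide, and the new methine carbon carries two identical acetyl groups, so it is no stereocentre.

**Step 5**
Reactants: 8 3-[(3R)-3-methyl-3-(triethylsilyloxy)pent-4-en-1-yl]pentane-2,4-dione
Product: 9 (2Z,6R)-3-acetyl-6-methyl-6-(triethylsilyloxy)octa-2,7-dien-2-yl trifluoromethanesulfonate
Conditions: Tf2O, Et3N, LiOSO2CF3, CH2Cl2, −78 °C to 0 °C
Reagents that add atoms: trifluoromethanesulfonic anhydride O=S(=O)(OS(=O)(=O)C(F)(F)F)C(F)(F)F
Why: O-sulfonylation of the lithium-chelated enolate (enol triflate formation) should give the Z isomer, and because the two acetyl groups of 8 are equivalent no regiochemical question arises.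

**Step 6**
Reactants: 10 mesityl oxide; 11 allyltrimethylsilane
Product: 12 4,4-dimethylhept-6-en-2-one
Conditions: TiCl4, CH2Cl2, −78 °C; then H2O
Reagents that add atoms: none
Why: Hosomi–Sakurai conjugate allylation of a β,β-disubstituted enone is a standard way to build the quaternary gem-dimethyl carbon C4 next to the acetonyl unit C5–C6–C7.

**Step 7**
Reactants: 12 4,4-dimethylhept-6-en-2-one
Product: 13 7-bromo-4,4-dimethylheptan-2-one
Conditions: HBr (gas), dibenzoyl peroxide (cat.), pentane, 0 °C, light
Reagents that add atoms: hydrogen bromide Br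
Why: Radical-chain anti-Markovnikov hydrobromination (peroxide effect) places bromine on the terminal carbon C1 and leaves the ketone untouched.

**Step 8**
Reactants: 13 7-bromo-4,4-dimethylheptan-2-one; 9 (2Z,6R)-3-acetyl-6-methyl-6-(triethylsilyloxy)octa-2,7-dien-2-yl trifluoromethanesulfonate
Product: 15 (3Z)-4,8,8-trimethyl-3-[(3R)-3-methyl-3-(triethylsilyloxy)pent-4-en-1-yl]undec-3-ene-2,10-dione, via alkylzinc bromide 14 (not isolated)
Conditions: Zn dust, I2 (cat.), DMA, 80 °C; then 9, PdCl2(dppf) (cat.), THF, 50 °C
Reagents that add atoms: none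
Why: In this Negishi coupling zinc insertion gives a ketone-tolerant alkylzinc reagent, and oxidative addition of zerovalent palladium to the electron-poor enol triflate, transmetalation and reductive elimination (dppf suppresses β-hydride elimination) form the C1–C10 bond under neutral conditions with retention of alkene geometry.

**Step 9**
Reactants: 15 (3Z)-4,8,8-trimethyl-3-[(3R)-3-methyl-3-(triethylsilyloxy)pent-4-en-1-yl]undec-3-ene-2,10-dione
Product: 18 (13R)-13-(triethylsilyloxy)labda-7,14-dien-6-one, via Michael adduct 16 (not isolated), via ketol 17 (not isolated)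
Conditions: O-allyl-N-(9-anthracenylmethyl)cinchonidinium bromide (10 mol %), 50 % aq KOH, toluene (dilute), 0 °C to 40 °C
Reagents that add atoms: none
Why: Proposed new method: interfacial hydroxide reversibly deprotonates the C6 methyl ketone, and its C5 enolate, held as a contact ion pair by the chiral ammonium cation, adds to C10 of the enone (Michael addition, 6-exo-trig, ring A); a proton shift gives the C7 enolate, which attacks the C8 methyl ketone (aldol addition, 6-(enolendo)-exo-trig, ring B), and E1cB loss of water from ketol 17 drains all equilibria into enone 18. The closest known reaction types are the base-mediated intramolecular Michael/aldol condensation (Robinson-type annulation) and the cinchona ammonium phase-transfer Michael addition of simple methyl ketone enolates to enones that is followed by aldol closure to scalemic cyclohexenones; new here are the tetrasubstituted acceptor and the double ring closure of an acyclic chain. C10 is set by the cation, whose anthracenylmethyl wall should leave only one face of the C9=C10 bond open to the tethered enolate (the remote C13 centre has no influence, so this is catalyst control, and any minor isomer is a separable diastereomer). C5 lies alpha to the C6 ketone and should settle under the basic conditions as the trans-fused 5α-H epimer, C9 is set when the C8–C9 enolate is protonated anti to the axial C10 methyl in the folded conformer, the epimer that reaches a chair aldol transition state with the C11 chain equatorial, and C8 becomes planar again and is set in steps 10 and 11. The step needs site selection among four enolisable positions and two aldol directions: attack through C7 or C17 before ring A exists would close eight- or ten-membered rings and is reversible, and in diketone 16 the C6 carbonyl, wedged between the C4 gem-dimethyl group and quaternary C10, is shielded and can only act as the enolate partner, so C7 adds to C8 and not C17 to C6. The gem-dialkyl effect of C4 in the tether and the irreversible dehydration should offset the low electrophilicity of the fully substituted acceptor.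

**Step 10**
Reactants: 18 (13R)-13-(triethylsilyloxy)labda-7,14-dien-6-one
Product: 19 (13R)-7α,8α-epoxy-13-(triethylsilyloxy)labd-14-en-6-one
Conditions: tBuOOH (decane), benzyltrimethylammonium hydroxide (cat.), THF, 0 °C to rt
Reagents that add atoms: tert-butyl hydroperoxide CC(C)(C)OO
Why: Weitz–Scheffer nucleophilic epoxidation touches only the enone, and the bulky peroxide anion should attack C8 from the α face because the β face is screened by the axial C10 methyl (1,3 to C8) and the axial C4 methyl, which sets C8 (oxygen α, methyl β) and C7.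

**Step 11**
Reactants: 19 (13R)-7α,8α-epoxy-13-(triethylsilyloxy)labd-14-en-6-one
Product: 20 (13R)-8α-hydroxy-13-(triethylsilyloxy)labd-14-en-6-one
Conditions: SmI2 (2.2 equiv), THF/MeOH, −78 °C
Reagents that add atoms: none
Why: Samarium diiodide reduction of an α,β-epoxy ketone cleaves only the C7–O bond next to the ketyl, so the C8–O bond and the 8α-hydroxy configuration are kept and the sensitive aldol is released under non-basic conditions.

**Step 12**
Reactants: 20 (13R)-8α-hydroxy-13-(triethylsilyloxy)labd-14-en-6-one
Product: 21 (13R)-13-(triethylsilyloxy)labd-14-ene-6α,8α-diol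
Conditions: SmI2 (excess), H2O (large excess), THF, rt
Reagents that add atoms: none
Why: Electron-transfer ketone reduction (samarium diiodide–water) runs through a ketyl and an organosamarium that place oxygen in the less crowded position, so it should give the equatorial 6α-alcohol, since the axial 6β position is flanked by two syn-axial methyl groups.

**Step 13**
Reactants: 21 (13R)-13-(triethylsilyloxy)labd-14-ene-6α,8α-diol; 22 angelic acid
Product: 24 (13R)-6α-angeloyloxy-13-(triethylsilyloxy)labd-14-en-8α-ol, via mixed anhydride 23 (not isolated)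
Conditions: 22, 2,4,6-trichlorobenzoyl chloride, Et3N, toluene, rt; then 21, 80 °C
Reagents that add atoms: none
Why: Yamaguchi-type mixed anhydride esterification run without a nucleophilic catalyst acylates the only secondary hydroxyl, transfers the angeloyl group without Z to E isomerisation, and leaves C6 unchanged because its C–O bond is not touched.

**Step 14**
Reactants: 24 (13R)-6α-angeloyloxy-13-(triethylsilyloxy)labd-14-en-8α-ol
Product: 25 (13R)-6α-angeloyloxylabd-14-ene-8α,13-diol (target)
Conditions: HF·pyridine, pyridine, THF, 0 °C to rt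
Reagents that add atoms: none
Why: Buffered fluoride-mediated desilylation removes the triethylsilyl group without ionising the tertiary allylic alcohol, hydrolysing the ester or isomerising the angelate.

**Compound list**
1 | (R)-(−)-linalool, (3R)-3,7-dimethylocta-1,6-dien-3-ol | C=C[C@](C)(O)CCC=C(C)C | starting material
2 | (3R)-3,7-dimethyl-3-(triethylsilyloxy)octa-1,6-diene | C=C[C@](C)(O[Si](CC)(CC)CC)CCC=C(C)C | intermediate
3 | (4R)-4-methyl-4-(triethylsilyloxy)hex-5-enal | C=C[C@](C)(O[Si](CC)(CC)CC)CCC=O | intermediate
4 | (4R)-4-methyl-4-(triethylsilyloxy)hex-5-enoic acid | C=C[C@](C)(O[Si](CC)(CC)CC)CCC(=O)O | intermediate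
5 | 2-thioxopyridin-1(2H)-yl (4R)-4-methyl-4-(triethylsilyloxy)hex-5-enoate | C=C[C@](C)(O[Si](CC)(CC)CC)CCC(=O)ON1C=CC=CC1=S | intermediate
6 | (3R)-5-iodo-3-methyl-3-(triethylsilyloxy)pent-1-ene | C=C[C@](C)(O[Si](CC)(CC)CC)CCI | intermediate
7 | pentane-2,4-dione (acetylacetone) | CC(=O)CC(C)=O | starting material
8 | 3-[(3R)-3-methyl-3-(triethylsilyloxy)pent-4-en-1-yl]pentane-2,4-dione | C=C[C@](C)(O[Si](CC)(CC)CC)CCC(C(C)=O)C(C)=O | intermediate
9 | (2Z,6R)-3-acetyl-6-methyl-6-(triethylsilyloxy)octa-2,7-dien-2-yl trifluoromethanesulfonate (triflate cis to acetyl) | C=C[C@](C)(O[Si](CC)(CC)CC)CC/C(C(C)=O)=C(\C)OS(=O)(=O)C(F)(F)F | intermediate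
10 | mesityl oxide (4-methylpent-3-en-2-one) | CC(=O)C=C(C)C | starting material
11 | allyltrimethylsilane | C=CC[Si](C)(C)C | starting material
12 | 4,4-dimethylhept-6-en-2-one | CC(=O)CC(C)(C)CC=C | intermediate
13 | 7-bromo-4,4-dimethylheptan-2-one | CC(=O)CC(C)(C)CCCBr | intermediate
14 | (4,4-dimethyl-6-oxoheptyl)zinc bromide | CC(=O)CC(C)(C)CCC[Zn]Br | intermediate
15 | (3Z)-4,8,8-trimethyl-3-[(3R)-3-methyl-3-(triethylsilyloxy)pent-4-en-1-yl]undec-3-ene-2,10-dione (long chain cis to acetyl) | C=C[C@](C)(O[Si](CC)(CC)CC)CC/C(C(C)=O)=C(\C)CCCC(C)(C)CC(C)=O | intermediate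
16 | (13R)-13-(triethylsilyloxy)-7,8-secolabd-14-ene-6,8-dione (ring A closed; 5α-H, 9α-H, 10β-methyl) | C=C[C@](C)(O[Si](CC)(CC)CC)CC[C@@H](C(C)=O)[C@@]1(C)CCCC(C)(C)[C@@H]1C(C)=O | intermediate
17 | (13R)-8β-hydroxy-13-(triethylsilyloxy)labd-14-en-6-one (ketol, axial hydroxyl expected) | C=C[C@](C)(O[Si](CC)(CC)CC)CC[C@@H]1[C@@]2(C)CCCC(C)(C)[C@@H]2C(=O)C[C@]1(C)O | intermediate
18 | (13R)-13-(triethylsilyloxy)labda-7,14-dien-6-one (trans-decalin; 5α-H, 9α-H, 10β-methyl) | C=C[C@](C)(O[Si](CC)(CC)CC)CC[C@@H]1[C@@]2(C)CCCC(C)(C)[C@@H]2C(=O)C=C1C | intermediate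
19 | (13R)-7α,8α-epoxy-13-(triethylsilyloxy)labd-14-en-6-one | C=C[C@](C)(O[Si](CC)(CC)CC)CC[C@@H]1[C@@]2(C)CCCC(C)(C)[C@@H]2C(=O)[C@H]3O[C@@]13C | intermediate
20 | (13R)-8α-hydroxy-13-(triethylsilyloxy)labd-14-en-6-one | C=C[C@](C)(O[Si](CC)(CC)CC)CC[C@@H]1[C@@]2(C)CCCC(C)(C)[C@@H]2C(=O)C[C@@]1(C)O | intermediate
21 | (13R)-13-(triethylsilyloxy)labd-14-ene-6α,8α-diol | C=C[C@](C)(O[Si](CC)(CC)CC)CC[C@@H]1[C@@]2(C)CCCC(C)(C)[C@@H]2[C@@H](O)C[C@@]1(C)O | intermediate
22 | angelic acid, (Z)-2-methylbut-2-enoic acid | OC(=O)/C(C)=C\C | starting material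
23 | angelic 2,4,6-trichlorobenzoic anhydride | O=C(OC(=O)/C(C)=C\C)c1c(Cl)cc(Cl)cc1Cl | intermediate
24 | (13R)-6α-angeloyloxy-13-(triethylsilyloxy)labd-14-en-8α-ol | C=C[C@](C)(O[Si](CC)(CC)CC)CC[C@@H]1[C@@]2(C)CCCC(C)(C)[C@@H]2[C@@H](OC(=O)/C(C)=C\C)C[C@@]1(C)O | intermediate
25 | (13R)-6α-angeloyloxylabd-14-ene-8α,13-diol | C=C[C@](C)(O)CC[C@@H]1[C@@]2(C)CCCC(C)(C)[C@@H]2[C@@H](OC(=O)/C(C)=C\C)C[C@@]1(C)O | target

Total step count: 14. Longest linear sequence: 12 (steps 1–5 and 8–14).

**Steps most likely to fail**

Step 9 (Proposed new method). Facial selection at C10 by the ion pair may be poor, or the Michael addition may stall on the hindered acceptor. The fallback gives up catalyst control and uses the resident C13 centre as a resolving handle. Setting out from 15, classical Robinson-type conditions (KOtBu, tBuOH/THF, rt to 60 °C) should close both rings to 18 together with the core-antipodal diastereomer of 18 F1. The two differ in their configuration relative to C13, so they are diastereomers that chromatography should separate. The route is rejoined at 18.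

Step 10. Facial selectivity may be poor, because stereoelectronically favoured axial attack of the peroxide anion on the β face competes with the sterically favoured α attack. The fallback switches from nucleophilic to electrophilic epoxidation. Setting out from 18, Luche reduction (NaBH4, CeCl3·7H2O, MeOH, 0 °C) should give the 6β-allylic alcohol F2. Peracid epoxidation (mCPBA, NaHCO3, CH2Cl2, 0 °C) takes the open α face of ring B Δ7 alkenes of this skeleton and prefers the trisubstituted alkene over the vinyl group, so it should give the 7α,8α-epoxy-6β-alcohol F3. Dess–Martin oxidation then returns to the route at 19.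

Step 12. Hydrogen may be delivered to the wrong face of C6, or the allylic silyloxy group may be lost reductively. The fallback replaces electron transfer by hydride delivery followed by thermodynamic equilibration. Setting out from 20, NaBH4 (MeOH, 0 °C) should attack from the open α face and give the axial 6β,8α-diol F4. Meerwein–Ponndorf–Verley/Oppenauer equilibration (Al(OiPr)3, catalytic acetone, toluene/iPrOH, reflux) should then relax the strongly strained axial alcohol to the equatorial epimer, coming back to the route at 21.

**Further compounds**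
F1 | step 9 | (13R)-13-(triethylsilyloxy)-ent-labda-7,14-dien-6-one core diastereomer (5β-H, 9β-H, 10α-methyl) | C=C[C@](C)(O[Si](CC)(CC)CC)CC[C@H]1[C@]2(C)CCCC(C)(C)[C@H]2C(=O)C=C1C
F2 | step 10 | (13R)-13-(triethylsilyloxy)labda-7,14-dien-6β-ol | C=C[C@](C)(O[Si](CC)(CC)CC)CC[C@@H]1[C@@]2(C)CCCC(C)(C)[C@@H]2[C@H](O)C=C1C
F3 | step 10 | (13R)-7α,8α-epoxy-13-(triethylsilyloxy)labd-14-en-6β-ol | C=C[C@](C)(O[Si](CC)(CC)CC)CC[C@@H]1[C@@]2(C)CCCC(C)(C)[C@@H]2[C@H](O)[C@H]3O[C@@]13C
F4 | step 12 | (13R)-13-(triethylsilyloxy)labd-14-ene-6β,8α-diol | C=C[C@](C)(O[Si](CC)(CC)CC)CC[C@@H]1[C@@]2(C)CCCC(C)(C)[C@@H]2[C@H](O)C[C@@]1(C)O
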